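## Structural features

The target 7 is an achiral wax ester, C34H60O3, made of an unbranched, fully saturated C26 acyl chain (carbonyl C1 to methyl C26) and a 4-hydroxyphenethyl alcohol part. The ester oxygen carries a two-carbon arm, O–CH2–CH2, whose second carbon is bound to C1 of the only ring, a benzene ring with a free hydroxyl group at C4. There is no stereocentre and no double bond outside the arene, so no stereocentres stand next to each other and nothing has to be controlled in space. The fragile groups are the aliphatic ester, which is open to hydroxide, alkoxide, hydride and strong carbon nucleophiles, and the free phenol, which is acidic, easily oxidised and a second site for acylation. A hidden weakness lies in the aryl–CH2–CH2–O–acyl unit, because a carbanion or an electropositive metal on the carbon β to the acyloxy group expels carboxylate and forms an olefin. The real difficulty is chemoselectivity and handling and not complexity: only the aliphatic oxygen may carry the acyl group, the chain must enter with exactly 26 carbons because homologous wax esters cannot be separated in practice, and every chain-bearing intermediate is a poorly soluble wax. The key step exploits the single bond between ring carbon C1, para to the oxygen, and the benzylic CH2 of the arm, an sp2–sp3 bond whose two carbons can both be supplied as halide electrophiles, so that the ester and the whole chain are already in place when it is formed.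

## Logic of the disconnections

7 ⇒ 6. The bond cut is the O–CH2 bond of a benzyl ether placed on the phenolic oxygen; the carbon skeleton is untouched. The free O–H is the one group of 7 that does not fit reductive nickel/zinc chemistry: it is acidic, and its anion could attack the primary bromide or the ester of the coupling partner. A benzyl ether is inert there and leaves under neutral hydrogenolysis. The gain is that the arene of 6 traces back to an article of commerce that already carries the mask, so protection costs no step and deprotection costs one. The forward step must stop at the benzylic C–O bond. This is met because the ester oxygen of 6 sits on a homobenzylic carbon, but the catalyst must not be poisoned by halide or metal traces from the step before.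

6 ⇒ 4 + 5. The bond cut is the single C–C bond between ring carbon C1 and the first CH2 of the arm. It is the only skeletal bond that joins the aromatic part to the chain-bearing part. Cutting it with both fragments as electrophiles avoids a 2-acyloxyethyl organometallic, which would fragment. The gain is full convergence: 5 is bought, and 4 holds all 28 aliphatic carbons and the ester. The forward step must join two different halides in preference to either homodimer, must not merely reduce them, and must spare the ester, the benzyl ether and the β-acyloxy arrangement. An sp2 iodide is paired with a primary sp3 bromide because nickel activates the two in different ways.

4 ⇒ 1 + 2 by way of 3. The bond cut is the acyl C–O bond of the ester, the most reliable bond of the molecule to form. It leads to 1, in which the chain length is fixed by purchase, and to 2, which brings the arm with its bromide; both are starting materials. The forward step demands full activation of the sparingly soluble 1 as 3 and an acylation that leaves the primary C–Br bond of 2 untouched. This argues for a telescoped, base-free procedure.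

## Other disconnections considered

Alternative 1: The cut removes two ring bonds of the arene, C1–C6 and C2–C3, so that the benzene ring is built from open-chain pieces, the aldehyde 4-oxobutyl hexacosanoate A1 and but-3-en-2-one A2.
- Forward key step: a secondary-amine enamine of A1 would add in conjugate fashion to A2, and the Michael adduct would close by intramolecular aldol condensation to the racemic cyclohexenone 2-(4-oxocyclohex-2-en-1-yl)ethyl hexacosanoate A3. A catalytic aerobic dehydrogenation of A3 (for example Pd(OCOCF3)2 under O2) would then give 7.
- In favour: the ring oxygen appears as a ketone and is unveiled as the phenol by the aromatisation itself, so no protecting group is needed. No aryl halide and no stoichiometric metal reductant are used. On these two points the alternative is the better of the two. On chain-length integrity it is the equal, since the chain still comes from 1.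
- Against: it constructs the one part of 7 that is cheaply bought, a para-substituted phenol ring. It sets a stereocentre at the arm-bearing ring carbon of A3 only to erase it.
- Mechanism: enamine and aldol chemistry is ionic and exposed to self-condensation of A1 and polymerisation of A2. The chosen plan forms one bond by a catalyst-controlled radical capture at nickel.
- Step economy: A1 needs about two steps from 1, followed by the annulation to A3 and the dehydrogenation, so four to five steps stand against three.

Alternative 2: The cut is at C10–C11 of the acyl chain, drawn as a double bond. It divides the chain into the C11 ester 2-(4-hydroxyphenyl)ethyl undec-10-enoate A4 and the C17 olefin heptadec-1-ene A5.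
- Forward key step: A4 and an excess of A5 would undergo cross-metathesis with the second-generation Grubbs catalyst, with loss of a gaseous C2 olefin. The expected main product is 2-(4-hydroxyphenyl)ethyl (E)-hexacos-10-enoate A6, and hydrogenation of the chain olefin of A6 would give 7.
- In favour: the ruthenium carbene tolerates the free phenol, so no protecting group is needed. The chain is assembled from C11 and C17 feedstocks that cost far less than 1. The count of three steps (selective acylation of the aliphatic hydroxyl to give A4, metathesis to A6, hydrogenation) equals that of the chosen plan. The alternative is thus the equal on step economy and the better on raw-material cost and protecting-group use. The new bond of A6 also lies far from any functional group, so β-elimination is no issue; on this structural point it is again the better.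
- Against: A4 and A5 are unhindered terminal olefins of the same reactivity class (type 1). The cross-product A6 would form statistically beside both homodimers, and the excess of A5 must be removed from a waxy mixture. More seriously, ruthenium hydride species from catalyst decay can move the double bond of A4 or A5 along the chain before metathesis. After hydrogenation this would leave C25 and C27 homologues of 7 that are practically inseparable. The chosen plan brings the chain in as one unit of defined length.
- Mechanism: reversible [2+2] cycloaddition and cycloreversion through ruthenacyclobutanes under thermodynamic control, against an irreversible sp2–sp3 bond formation.

Alternative 3: The cut is at C9–C10 of the acyl chain, which divides it into the half-ester 10-[2-(4-acetoxyphenyl)ethoxy]-10-oxodecanoic acid A7 and octadecanoic acid A8.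
- Forward key step: mixed Kolbe electrolysis of A7 with an excess of A8 at a Pt anode. The two carboxylates would decarboxylate to a C9 radical with the ester terminus and a C17 radical, which combine to 2-(4-acetoxyphenyl)ethyl hexacosanoate A9. Selective removal of the aryl acetate of A9 would give 7. The phenol is acetylated before electrolysis, since a free phenol is oxidised at a lower potential than a carboxylate.
- In favour: commodity acids, electrons as the only reagent and no metal waste, so on cost and waste of the bond-forming step the alternative is the better. There is no pathway for chain isomerisation, and the two symmetrical dimers differ strongly from A9 in size and polarity. On chain-length integrity it is the equal of the chosen plan.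
- Against: radical pairing is statistical, so much of A7 would be lost to its own dimer even with A8 in excess. Disproportionation and over-oxidation to cations (Hofer–Moest pathway) compete, and waxy products can coat the anode. The aryl acetate is at risk of transesterification in the partly neutralised alcoholic electrolyte, while a sturdier ether would make the ring easier to oxidise. The final deacetylation of A9 must distinguish an aryl ester from an alkyl ester, whereas hydrogenolysis in the chosen plan is orthogonal by mechanism.
- Mechanism: uncontrolled radical–radical coupling at an electrode, against radical capture by a nickel centre that enforces cross-selectivity.
- Step economy: A7 needs two to three steps, then electrolysis and deacetylation, so four to five steps stand against three.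

Key step: step 2

Assumption: 1, 2 and 5 are taken as purchasable, and in alternative 3 the phenol is taken to be acetylated before the electrolysis, since a free phenol would not survive the anode.

## Route

Step 1
Reactants: 1 hexacosanoic acid, 2 2-bromoethanol
Product: 4 2-bromoethyl hexacosanoate, via hexacosanoyl chloride 3 (not isolated)
Conditions: (COCl)2 (1.5 equiv), DMF (cat.), toluene, 50 °C; evaporate; then 2-bromoethanol (2, 1.3 equiv), toluene, 60 °C, N2 sweep
Reagents that add atoms: none
Why: DMF-catalysed chlorination of the acid by oxalyl chloride gives the acyl chloride 3, which acylates the primary hydroxyl of 2 by nucleophilic acyl substitution (esterification through an acid chloride). Working without an amine base lets HCl leave as gas and keeps soluble chloride and nucleophilic amines away from the primary C–Br bond, so neither halide exchange nor quaternisation is expected.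

Step 2
Reactants: 4 2-bromoethyl hexacosanoate, 5 1-(benzyloxy)-4-iodobenzene
Product: 6 2-[4-(benzyloxy)phenyl]ethyl hexacosanoate
Conditions: 5 (1.2 equiv), NiI2·xH2O (10 mol%), 4,4'-di-tert-butyl-2,2'-bipyridine (10 mol%), pyridine (10 mol%), Zn powder (2 equiv), DMPU/THF, 60 °C
Reagents that add atoms: none
Why: Zn reduces the NiI2–bipyridine complex to zerovalent nickel, which adds oxidatively to the C–I bond of 5 and gives an arylnickel iodide that holds divalent nickel. A monovalent nickel halide abstracts the bromine atom of 4, the primary 2-(acyloxy)ethyl radical is captured by the arylnickel species, and the trivalent aryl(alkyl)nickel complex eliminates reductively, which forms the bond between ring carbon C1 and the CH2 of the arm and returns monovalent nickel to carry the radical chain or to be reduced again by Zn. The closest known reaction type is the nickel-catalysed reductive cross-electrophile coupling of aryl iodides with primary alkyl bromides with a metal powder as terminal reductant. No ring is closed and no stereocentre is made. The step needs cross-coupling in preference to either homo-coupling, and the substrates secure this themselves: the sp2 iodide reacts by two-electron oxidative addition and the sp3 bromide by halogen-atom abstraction, so each enters the cycle at a different nickel species. It also needs the 2-acyloxyethyl unit to survive: the radical has no productive way to lose the ester (a 1,2-acyloxy shift would be degenerate), no alkylzinc or alkylmagnesium reagent that could expel carboxylate and an olefin is preformed, and the trivalent nickel intermediate is expected to eliminate reductively faster than it β-eliminates. The alkyl ester and the benzyl ether are not expected to react with Zn or low-valent nickel at 60 °C, and THF keeps the waxy bromide 4 in solution.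

Step 3
Reactants: 6 2-[4-(benzyloxy)phenyl]ethyl hexacosanoate
Product: 7 2-(4-hydroxyphenyl)ethyl hexacosanoate
Conditions: H2 (1 atm), Pd/C (10 wt% Pd), THF/EtOAc, 40 °C
Reagents that add atoms: none
Why: Heterogeneous hydrogenolysis of the benzyl aryl ether cleaves only the benzylic O–CH2 bond; the ester oxygen of 6 sits on a homobenzylic carbon and the saturated chain offers nothing to reduce, so toluene is the only by-product. The warm solvent mixture keeps the wax dissolved so that the catalyst surface stays accessible.

## Compound list

1 | hexacosanoic acid | CCCCCCCCCCCCCCCCCCCCCCCCCC(=O)O | starting material
2 | 2-bromoethanol | OCCBr | starting material
3 | hexacosanoyl chloride | CCCCCCCCCCCCCCCCCCCCCCCCCC(=O)Cl | intermediate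
4 | 2-bromoethyl hexacosanoate | CCCCCCCCCCCCCCCCCCCCCCCCCC(=O)OCCBr | intermediate
5 | 1-(benzyloxy)-4-iodobenzene | Ic1ccc(OCc2ccccc2)cc1 | starting material
6 | 2-[4-(benzyloxy)phenyl]ethyl hexacosanoate | CCCCCCCCCCCCCCCCCCCCCCCCCC(=O)OCCc1ccc(OCc2ccccc2)cc1 | intermediate
7 | 2-(4-hydroxyphenyl)ethyl hexacosanoate | CCCCCCCCCCCCCCCCCCCCCCCCCC(=O)OCCc1ccc(O)cc1 | target

## Step count and least certain steps

Total step count: 3. Longest linear sequence: 3 steps (1 → 4 → 6 → 7); 2 and 5 enter as purchased materials.

Step 2 (key step). The most likely failure is loss of cross-selectivity: aryl–aryl homocoupling and hydrodehalogenation of the iodide take over when the waxy bromide is poorly dissolved or reacts slowly. A second failure is reductive fragmentation of the alkyl partner, in which direct zinc insertion into the C–Br bond is followed by β-elimination of the carboxylate. The fallback forms the same ring–CH2 bond with reversed polarity before the ester exists, so β-acyloxy loss cannot occur. It sets out from 5: magnesium insertion in THF gives [4-(benzyloxy)phenyl]magnesium iodide F1, which opens oxirane under CuBr·SMe2 catalysis (THF, −30 to 0 °C, then dilute aqueous HCl) to 2-[4-(benzyloxy)phenyl]ethan-1-ol F2. F2 is then acylated in warm toluene with 3, made from 1 as in step 1, and the route is rejoined at 6.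

Step 1. The most likely failure is incomplete chlorination of the sparingly soluble C26 acid, after which activated and unactivated acid condense with each other and part of the chain is never esterified. Carry-over of oxalyl chloride that consumes 2 is a second risk. The fallback gives up acyl activation: direct Fischer esterification sets out from 1 and an excess of 2 (TsOH·H2O cat., toluene, reflux, azeotropic removal of water) and comes back to the route at 4. It involves no chloride at any stage and makes no compound outside the list, so its entry is F0.

Step 3. The most likely failure is stalling of the hydrogenolysis, through poisoning of the catalyst by traces of iodide, zinc or nickel carried over from step 2, or through deposition of the wax on the catalyst. The fallback replaces hydrogenation by Lewis-acid cleavage: BCl3 with pentamethylbenzene as benzyl-cation scavenger in CH2Cl2, started at −78 °C and warmed to about −20 °C so that the wax redissolves, sets out from 6 and arrives directly at 7. The aliphatic ester is expected to survive at these temperatures, and no compound outside the list arises on the way, so its entry is F0.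

## Further compounds

F1 | step 2 | [4-(benzyloxy)phenyl]magnesium iodide | I[Mg]c1ccc(OCc2ccccc2)cc1
F2 | step 2 | 2-[4-(benzyloxy)phenyl]ethan-1-ol | OCCc1ccc(OCc2ccccc2)cc1
F0 | step 1 | none | none
F0 | step 3 | none | none
A1 | alternative 1 | 4-oxobutyl hexacosanoate | CCCCCCCCCCCCCCCCCCCCCCCCCC(=O)OCCCC=O
A2 | alternative 1 | but-3-en-2-one (methyl vinyl ketone) | C=CC(C)=O
A3 | alternative 1 | racemic 2-(4-oxocyclohex-2-en-1-yl)ethyl hexacosanoate | CCCCCCCCCCCCCCCCCCCCCCCCCC(=O)OCCC1C=CC(=O)CC1
A4 | alternative 2 | 2-(4-hydroxyphenyl)ethyl undec-10-enoate | C=CCCCCCCCCC(=O)OCCc1ccc(O)cc1
A5 | alternative 2 | heptadec-1-ene | C=CCCCCCCCCCCCCCCC
A6 | alternative 2 | 2-(4-hydroxyphenyl)ethyl (E)-hexacos-10-enoate | CCCCCCCCCCCCCCC/C=C/CCCCCCCCC(=O)OCCc1ccc(O)cc1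
A7 | alternative 3 | 10-[2-(4-acetoxyphenyl)ethoxy]-10-oxodecanoic acid | OC(=O)CCCCCCCCC(=O)OCCc1ccc(OC(C)=O)cc1
A8 | alternative 3 | octadecanoic acid (stearic acid) | CCCCCCCCCCCCCCCCCC(=O)O
A9 | alternative 3 | 2-(4-acetoxyphenyl)ethyl hexacosanoate | CCCCCCCCCCCCCCCCCCCCCCCCCC(=O)OCCc1ccc(OC(C)=O)cc1
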